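**Plan**

- Retrosynthesis cuts, in this order: the Ca–CO2Me bond (Ca = acrylate carbon on C2, benzofuran numbering) back to Ca–B; the tiglate ester C–O bond; the C5–acetyl bond back to C5–Br; the C2–C3 bond of the dihydrofuran; the ArO–CH2 bond of a propargyl ether.
- Enabling feature: C2 carries the ring oxygen O1, is allylic to the Ca=CH2 unit and is bonded to the oxygenated C3. This array is what an allyl metal with an aryloxy group on its γ-carbon gives on adding to an aldehyde, the middle allene carbon becoming Ca.
- Forward: the benzene ring is bought. O-propargylation and isomerisation give the aryloxyallene aldehyde, and the dihydrofuran ring (O1–C2–C3–C3a–C7a) closes in the borylative cyclisation with boron left on Ca.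
- Then C3–OH is acetylated, C5–Br becomes acetyl, the ketone is reduced, the carbinol is tigloylated, and Ca–B is carbonylated last, so the acrylate never meets a free cis C3–OH or the nucleophilic reagents of earlier steps.
- Stereochemistry: C2 and C3 (2S,3S, cis) come from the copper–bisphosphine cyclisation, the side-chain (S)-carbinol from Noyori–Ikariya transfer hydrogenation, and the E alkene is bought with tigloyl chloride.

Key step: step 3

Remark: the sense of induction of the copper catalyst on this substrate cannot be predicted with certainty; (R,R)-Ph-BPE, 1,2-bis[(2R,5R)-2,5-diphenylphospholan-1-yl]ethane, is written, and its mirror image is to be used if a first run shows the (2R,3R) series.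

**Route**

Step 1
Reactants: 1 5-bromo-2-hydroxybenzaldehyde; 2 propargyl bromide
Product: 3 5-bromo-2-(prop-2-yn-1-yloxy)benzaldehyde
Conditions: K2CO3 (1.5 equiv), DMF, rt
Reagents that add atoms: none
Why: Williamson ether synthesis, in which the phenoxide (acidified by the ortho formyl group) displaces bromide from the primary propargylic halide by SN2 while aldehyde and aryl bromide are inert to K2CO3.

Step 2
Reactants: 3 5-bromo-2-(prop-2-yn-1-yloxy)benzaldehyde
Product: 4 5-bromo-2-(propa-1,2-dien-1-yloxy)benzaldehyde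
Conditions: KOtBu (0.2 equiv), THF, 0 °C to rt
Reagents that add atoms: none
Why: Base-catalysed propargyl-to-allenyl ether isomerisation (prototropic 1,3-shift through the oxygen-stabilised propargyl/allenyl anion), which should stop at the aryloxyallene with substoichiometric base, the non-enolisable aldehyde adding tert-butoxide only reversibly.

Step 3
Reactants: 4 5-bromo-2-(propa-1,2-dien-1-yloxy)benzaldehyde; 5 bis(pinacolato)diboron
Product: 7 (2S,3S)-5-bromo-2-[1-(4,4,5,5-tetramethyl-1,3,2-dioxaborolan-2-yl)ethenyl]-2,3-dihydro-1-benzofuran-3-ol, via O-boryl ether 6 (not isolated)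
Conditions: CuCl (5 mol%), (R,R)-Ph-BPE (6 mol%), NaOtBu (10 mol%), 5 (1.1 equiv), THF, 0 °C to rt; then aq NH4Cl
Reagents that add atoms: none
Why: Proposed new method: the ligated Cu–Bpin species formed from CuCl, NaOtBu and 5 should add syn across the terminal C=C of the allene on the face remote from the aryloxy group, boron going to the central carbon, and the resulting Z 2-boryl-3-aryloxyallyl copper species should add through its oxygen-bearing γ-carbon to the ortho aldehyde in a closed six-membered chair-like transition state, after which the copper alkoxide is borylated by 5 to give 6 and return Cu–Bpin. The closest known reaction type is the copper-catalysed borylative coupling of monosubstituted allenes with aldehydes and ketones through 2-borylallyl copper species, known intermolecularly and in ring-closing form for carbon-tethered allenyl ketones, with the γ-selective syn addition of Z γ-alkoxyallyl boron reagents to aldehydes as the stoichiometric model; new is the aryloxyallene joined to the aldehyde through the arene. The dihydrofuran ring closes in a 5-exo-trig mode as C2 attacks the formyl carbon and makes the C2–C3 bond. The cis relation of C2 and C3 should follow from the Z geometry of the allyl copper species in the closed transition state (syn adduct), and the absolute configuration of both centres from the enantiopure bisphosphine on copper, which selects the aldehyde face. The step needs borylcupration of the allene to outrun 1,2-addition of Cu–Bpin to the aldehyde and borylation of the C–Br bond, which the high reactivity of allenes toward Cu–B addition, the catalytic amount of alkoxide and the low temperature should secure, while the non-enolisable aldehyde held two atoms from the ether oxygen makes ring closure fast.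

Step 4
Reactants: 7 (2S,3S)-5-bromo-2-[1-(4,4,5,5-tetramethyl-1,3,2-dioxaborolan-2-yl)ethenyl]-2,3-dihydro-1-benzofuran-3-ol
Product: 8 (2S,3S)-5-bromo-2-[1-(4,4,5,5-tetramethyl-1,3,2-dioxaborolan-2-yl)ethenyl]-2,3-dihydro-1-benzofuran-3-yl acetate
Conditions: Ac2O (1.5 equiv), pyridine (3 equiv), 4-(dimethylamino)pyridine (5 mol%), CH2Cl2, 0 °C to rt
Reagents that add atoms: acetic anhydride, CC(=O)OC(C)=O
Why: Nucleophile-catalysed O-acylation of the secondary benzylic alcohol with retention at C3, placed here so that no free cis C3–OH remains to lactonise onto the ester made in step 8, the pinacol alkenylboronate being inert to Ac2O and pyridine.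

Step 5
Reactants: 8 (2S,3S)-5-bromo-2-[1-(4,4,5,5-tetramethyl-1,3,2-dioxaborolan-2-yl)ethenyl]-2,3-dihydro-1-benzofuran-3-yl acetate; 9 tributyl(1-ethoxyethenyl)stannane
Product: 11 (2S,3S)-5-acetyl-2-[1-(4,4,5,5-tetramethyl-1,3,2-dioxaborolan-2-yl)ethenyl]-2,3-dihydro-1-benzofuran-3-yl acetate, via enol ether 10 (not isolated)
Conditions: Pd(PPh3)4 (5 mol%), 9 (1.3 equiv), toluene, 95 °C; then 1 M aq HCl, THF, 0 °C
Reagents that add atoms: water, O
Why: Migita–Kosugi–Stille coupling of the aryl bromide with the α-ethoxyvinylstannane as an acetyl equivalent, run without base or fluoride so that the alkenyl–boron bond does not transmetalate, followed by mild acid hydrolysis of the aryl enol ether to the methyl ketone, leaving C2 and C3 untouched.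

Step 6
Reactants: 11 (2S,3S)-5-acetyl-2-[1-(4,4,5,5-tetramethyl-1,3,2-dioxaborolan-2-yl)ethenyl]-2,3-dihydro-1-benzofuran-3-yl acetate
Product: 12 (2S,3S)-5-[(1S)-1-hydroxyethyl]-2-[1-(4,4,5,5-tetramethyl-1,3,2-dioxaborolan-2-yl)ethenyl]-2,3-dihydro-1-benzofuran-3-yl acetate
Conditions: RuCl[(S,S)-TsDPEN](p-cymene) (1 mol%), HCO2H/Et3N (5:2), CH2Cl2, rt
Reagents that add atoms: none
Why: Noyori–Ikariya asymmetric transfer hydrogenation, in which the (S,S)-TsDPEN ruthenium hydride should deliver hydrogen to the Re face of the aryl methyl ketone through the outer-sphere six-membered transition state and set the (S)-carbinol under catalyst control, esters, the alkenylboronate and the C=C bond not being reduced.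

Step 7
Reactants: 12 (2S,3S)-5-[(1S)-1-hydroxyethyl]-2-[1-(4,4,5,5-tetramethyl-1,3,2-dioxaborolan-2-yl)ethenyl]-2,3-dihydro-1-benzofuran-3-yl acetate; 13 tigloyl chloride, (2E)-2-methylbut-2-enoyl chloride
Product: 14 (1S)-1-{(2S,3S)-3-(acetyloxy)-2-[1-(4,4,5,5-tetramethyl-1,3,2-dioxaborolan-2-yl)ethenyl]-2,3-dihydro-1-benzofuran-5-yl}ethyl (2E)-2-methylbut-2-enoate
Conditions: 13 (1.5 equiv), pyridine (3 equiv), 4-(dimethylamino)pyridine (10 mol%), CH2Cl2, 0 °C to rt
Reagents that add atoms: none
Why: Acyl transfer from the acid chloride through the N-acylpyridinium ion (nucleophilic catalysis) esterifies the carbinol oxygen without breaking its C–O bond, so the (S) configuration is kept, and the E tiglate geometry is the thermodynamically preferred one.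

Step 8
Reactants: 14 (1S)-1-{(2S,3S)-3-(acetyloxy)-2-[1-(4,4,5,5-tetramethyl-1,3,2-dioxaborolan-2-yl)ethenyl]-2,3-dihydro-1-benzofuran-5-yl}ethyl (2E)-2-methylbut-2-enoate
Product: 15 methyl 2-[(2S,3S)-3-(acetyloxy)-5-{(1S)-1-[(2E)-2-methylbut-2-enoyloxy]ethyl}-2,3-dihydro-1-benzofuran-2-yl]prop-2-enoate
Conditions: Pd(OAc)2 (5 mol%), PPh3 (10 mol%), p-benzoquinone (1.5 equiv), CO (1 atm), MeOH/THF, rt
Reagents that add atoms: carbon monoxide, [C-]#[O+]; methanol, CO
Why: Oxidative alkoxycarbonylation of an alkenylboronate by divalent palladium (boron-to-palladium transmetalation, CO insertion, methanolysis of the acyl palladium species, benzoquinone reoxidising zerovalent palladium) should give the methyl acrylate at Ca, the neutral base-free medium at rt sparing the acetate, the tiglate and the allylic C2–O bond.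

**Compound list**

1 | 5-bromo-2-hydroxybenzaldehyde | O=Cc1cc(Br)ccc1O | starting material
2 | propargyl bromide (3-bromoprop-1-yne) | C#CCBr | starting material
3 | 5-bromo-2-(prop-2-yn-1-yloxy)benzaldehyde | C#CCOc1ccc(Br)cc1C=O | intermediate
4 | 5-bromo-2-(propa-1,2-dien-1-yloxy)benzaldehyde | C=C=COc1ccc(Br)cc1C=O | intermediate
5 | bis(pinacolato)diboron | CC1(C)OB(B2OC(C)(C)C(C)(C)O2)OC1(C)C | starting material
6 | 2-({(2S,3S)-5-bromo-2-[1-(4,4,5,5-tetramethyl-1,3,2-dioxaborolan-2-yl)ethenyl]-2,3-dihydro-1-benzofuran-3-yl}oxy)-4,4,5,5-tetramethyl-1,3,2-dioxaborolane | C=C(B1OC(C)(C)C(C)(C)O1)[C@@H]1Oc2ccc(Br)cc2[C@@H]1OB1OC(C)(C)C(C)(C)O1 | intermediate (not isolated)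
7 | (2S,3S)-5-bromo-2-[1-(4,4,5,5-tetramethyl-1,3,2-dioxaborolan-2-yl)ethenyl]-2,3-dihydro-1-benzofuran-3-ol | C=C(B1OC(C)(C)C(C)(C)O1)[C@@H]1Oc2ccc(Br)cc2[C@@H]1O | intermediate
8 | (2S,3S)-5-bromo-2-[1-(4,4,5,5-tetramethyl-1,3,2-dioxaborolan-2-yl)ethenyl]-2,3-dihydro-1-benzofuran-3-yl acetate | C=C(B1OC(C)(C)C(C)(C)O1)[C@@H]1Oc2ccc(Br)cc2[C@@H]1OC(C)=O | intermediate
9 | tributyl(1-ethoxyethenyl)stannane | C=C(OCC)[Sn](CCCC)(CCCC)CCCC | starting material
10 | (2S,3S)-5-(1-ethoxyethenyl)-2-[1-(4,4,5,5-tetramethyl-1,3,2-dioxaborolan-2-yl)ethenyl]-2,3-dihydro-1-benzofuran-3-yl acetate | C=C(B1OC(C)(C)C(C)(C)O1)[C@@H]1Oc2ccc(C(=C)OCC)cc2[C@@H]1OC(C)=O | intermediate (not isolated)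
11 | (2S,3S)-5-acetyl-2-[1-(4,4,5,5-tetramethyl-1,3,2-dioxaborolan-2-yl)ethenyl]-2,3-dihydro-1-benzofuran-3-yl acetate | C=C(B1OC(C)(C)C(C)(C)O1)[C@@H]1Oc2ccc(C(C)=O)cc2[C@@H]1OC(C)=O | intermediate
12 | (2S,3S)-5-[(1S)-1-hydroxyethyl]-2-[1-(4,4,5,5-tetramethyl-1,3,2-dioxaborolan-2-yl)ethenyl]-2,3-dihydro-1-benzofuran-3-yl acetate | C=C(B1OC(C)(C)C(C)(C)O1)[C@@H]1Oc2ccc([C@H](C)O)cc2[C@@H]1OC(C)=O | intermediate
13 | tigloyl chloride, (2E)-2-methylbut-2-enoyl chloride | C/C=C(\C)C(Cl)=O | starting material
14 | (1S)-1-{(2S,3S)-3-(acetyloxy)-2-[1-(4,4,5,5-tetramethyl-1,3,2-dioxaborolan-2-yl)ethenyl]-2,3-dihydro-1-benzofuran-5-yl}ethyl (2E)-2-methylbut-2-enoate | C=C(B1OC(C)(C)C(C)(C)O1)[C@@H]1Oc2ccc([C@H](C)OC(=O)/C(C)=C/C)cc2[C@@H]1OC(C)=O | intermediate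
15 | methyl 2-[(2S,3S)-3-(acetyloxy)-5-{(1S)-1-[(2E)-2-methylbut-2-enoyloxy]ethyl}-2,3-dihydro-1-benzofuran-2-yl]prop-2-enoate | C=C(C(=O)OC)[C@@H]1Oc2ccc([C@H](C)OC(=O)/C(C)=C/C)cc2[C@@H]1OC(C)=O | target

**Step count and risks**

Total step count: 8. Longest linear sequence: 8 steps (1 to 15).

Steps most likely to fail:

1. Step 3 (borylative cyclisation). The ring-closing addition may proceed with poor facial selectivity or through a partly isomerised allyl copper species, eroding ee or the cis/trans ratio, or Cu–Bpin may be diverted into 1,2-borylation of the aldehyde. The fallback uses known chemistry, sets out from 4 and comes back at 7.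
   - Diboration of the terminal allene bond of 4 with 5 under Pt(dba)2/PCy3 catalysis in toluene at 50 °C (a known reaction of monosubstituted allenes, the bulky phosphine directing both boron atoms to the unsubstituted double bond) would give 5-bromo-2-{[(1Z)-2,3-bis(4,4,5,5-tetramethyl-1,3,2-dioxaborolan-2-yl)prop-1-en-1-yl]oxy}benzaldehyde F1.
   - As a γ-aryloxy 2-borylallylboronate, F1 should cyclise on warming, without catalyst, by intramolecular allylboration through a closed chair transition state to the racemic cis boryl ether F2. This is known reactivity of 2-borylallylboronates and of Z γ-alkoxyallylboronates, which give syn adducts.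
   - Aqueous work-up gives the racemic cis alcohol F3.
   - Acylative kinetic resolution with isobutyric anhydride, iPr2NEt and the enantiopure isothiourea acyl-transfer catalyst 2-phenyl-2,3-dihydroimidazo[2,1-b][1,3]benzothiazole is a method established for secondary benzylic alcohols. The (2R) or (2S) antipode is chosen in a trial run so that the (2R,3R)-alcohol is the one acylated. This would convert the unwanted enantiomer into the (2R,3R) isobutyrate F4 and leave 7, which is separated by chromatography and enters step 4.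

2. Step 8 (oxidative methoxycarbonylation). Transmetalation of the hindered 1,1-disubstituted alkenylboronate to divalent palladium may be slower than protodeboronation or oxidative homocoupling, or phosphine and palladium may ionise the allylic C2–O bond once the acrylate has formed. The fallback sets out from 14 and comes back at 15.
   - KHF2 in aqueous MeOH converts the pinacol boronate into the potassium alkenyltrifluoroborate F5.
   - Iododeboronation with NaI and TsN(Cl)Na (chloramine-T) in THF/H2O at rt, a mild ipso-substitution known for alkenyltrifluoroborates, gives the alkenyl iodide F6.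
   - Methoxycarbonylation of F6 with PdCl2(PPh3)2, CO (1 atm), MeOH and iPr2NEt in DMF at 40 °C (carbonylation of an alkenyl iodide through oxidative addition to zerovalent palladium) gives 15.

3. Step 2 (propargyl-to-allenyl isomerisation). tert-Butoxide-induced hydride transfer between aldehyde molecules (Tishchenko or Cannizzaro type) or further prototropy to the 1-propynyl ether may compete with the clean 1,3-shift. The fallback sets out from 3 and comes back at 4.
   - Acetalisation with HC(OMe)3 in MeOH and catalytic p-toluenesulfonic acid monohydrate gives 4-bromo-2-(dimethoxymethyl)-1-(prop-2-yn-1-yloxy)benzene F7.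
   - KOtBu in THF isomerises it, with no electrophilic carbonyl present, to 4-bromo-2-(dimethoxymethyl)-1-(propa-1,2-dien-1-yloxy)benzene F8.
   - Brief hydrolysis with catalytic pyridinium p-toluenesulfonate in wet acetone at rt returns 4; benzaldehyde dimethyl acetals are expected to hydrolyse much faster than aryl allenyl ethers.

**Further compounds**

F1 | step 3 | 5-bromo-2-{[(1Z)-2,3-bis(4,4,5,5-tetramethyl-1,3,2-dioxaborolan-2-yl)prop-1-en-1-yl]oxy}benzaldehyde | O=Cc1cc(Br)ccc1O/C=C(\CB1OC(C)(C)C(C)(C)O1)B1OC(C)(C)C(C)(C)O1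
F2 | step 3 | racemic cis boryl ether, 6 together with its (2R,3R)-enantiomer | C=C(B1OC(C)(C)C(C)(C)O1)[C@@H]1Oc2ccc(Br)cc2[C@@H]1OB1OC(C)(C)C(C)(C)O1.C=C(B1OC(C)(C)C(C)(C)O1)[C@H]1Oc2ccc(Br)cc2[C@H]1OB1OC(C)(C)C(C)(C)O1
F3 | step 3 | racemic cis alcohol, 7 together with its (2R,3R)-enantiomer | C=C(B1OC(C)(C)C(C)(C)O1)[C@@H]1Oc2ccc(Br)cc2[C@@H]1O.C=C(B1OC(C)(C)C(C)(C)O1)[C@H]1Oc2ccc(Br)cc2[C@H]1O
F4 | step 3 | (2R,3R)-5-bromo-2-[1-(4,4,5,5-tetramethyl-1,3,2-dioxaborolan-2-yl)ethenyl]-2,3-dihydro-1-benzofuran-3-yl 2-methylpropanoate | C=C(B1OC(C)(C)C(C)(C)O1)[C@H]1Oc2ccc(Br)cc2[C@H]1OC(=O)C(C)C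
F5 | step 8 | potassium {1-[(2S,3S)-3-(acetyloxy)-5-{(1S)-1-[(2E)-2-methylbut-2-enoyloxy]ethyl}-2,3-dihydro-1-benzofuran-2-yl]ethenyl}trifluoroborate | C=C([B-](F)(F)F)[C@@H]1Oc2ccc([C@H](C)OC(=O)/C(C)=C/C)cc2[C@@H]1OC(C)=O.[K+]
F6 | step 8 | (1S)-1-[(2R,3S)-3-(acetyloxy)-2-(1-iodoethenyl)-2,3-dihydro-1-benzofuran-5-yl]ethyl (2E)-2-methylbut-2-enoate (same spatial arrangement as 14; the C2 descriptor changes only through the priority of iodine) | C=C(I)[C@@H]1Oc2ccc([C@H](C)OC(=O)/C(C)=C/C)cc2[C@@H]1OC(C)=O
F7 | step 2 | 4-bromo-2-(dimethoxymethyl)-1-(prop-2-yn-1-yloxy)benzene | C#CCOc1ccc(Br)cc1C(OC)OC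
F8 | step 2 | 4-bromo-2-(dimethoxymethyl)-1-(propa-1,2-dien-1-yloxy)benzene | C=C=COc1ccc(Br)cc1C(OC)OC
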